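## Structural features

The target is a 2H-chromene (benzo ring A fused to pyran ring B). Its C6 is joined by a saturated Cα–Cβ bridge to a benzene-1,2-diol (ring C), at the ring-C carbon next to the two hydroxyl-bearing carbons. C2 of ring B is the only stereocentre: a fully substituted carbon of S configuration carrying O1, a methyl group, the ring alkene carbon C3 and a five-carbon chain that ends in an (E)-2-methylallylic alcohol. With no neighbouring stereocentre, the problem is one of absolute configuration only. The fragile groups are the catechol (oxidation to the quinone in air or base), the styrenic C3=C4 bond and the tertiary aryl ether C2–O1 (acid, hydrogenation), and the primary allylic alcohol with its trisubstituted alkene. The real difficulty is twofold: a tertiary ether stereocentre as one enantiomer, and a saturated two-carbon bridge between two arenes in a molecule whose two alkenes rule out a stilbene hydrogenation. The key step exploits the Cα–Cβ unit. Because it is flanked by C6 of ring A and by ring C, both aryl–CH2 bonds can be made on a vinylboron: ring C as the group migrating from boron, ring A as the electrophile, with boron left on Cβ as a benzylic handle that is later replaced by hydrogen. Ring C is attached ortho to an oxygen, which is exactly where directed lithiation of a protected catechol places the metal.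

## Logic of the disconnections

18 to 17: the two phenolic O–H bonds are traced back to O–CH2OCH3 acetals. A free catechol would not survive organolithium, palladium or fluoride chemistry, and the acetals also serve as directing groups earlier. The forward step must cleave two aryl acetals with acid mild enough to spare the allylic alcohol and the C2–O1 bond, with air excluded.

17 to 15 (through 16): the Cβ–H bond is traced back to a Cβ–B bond and the primary O–H to an O–Si bond. Fluoride strong enough to break the benzylic C–B bond cannot spare a primary silyl ether, so loss of silicon is planned into this same operation and not left for the acid step. The forward step must protonate Cβ cleanly; its configuration is irrelevant.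

15 to 9, 11 and 12 (through 13 and 14): the cuts are C6–Cα and Cβ–ring C, both on the two carbons of 12. This removes the whole bridge in one operation, joins the two halves convergently, and needs no reduction near the chromene alkene. The demand is that the 1,2-metalate shift outruns direct transfer of aryl or vinyl from boron to palladium.

11 to 10: two O–C bonds of the acetals are cut. The forward step is a double O-alkylation.

9 to 8: the C3=C4 bond of ring B is cut to two terminal alkenes. This opens ring B to an acyclic ether whose stereocentre is already in place. The catalyst must close onto the hindered vinyl group and leave the trisubstituted side-chain alkene alone.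

8 to 7: the styrene C=CH2 bond is traced back to a formyl group, which also activates the next cut.

7 to 4 and 5 (through 6): the aryl C–O bond (the future O1–C8a) is cut. The C–O bond at the stereocentre stays intact, so the configuration of the tertiary alcohol passes unchanged into C2. The demand is an intermolecular substitution at an aromatic carbon by a hindered tertiary alkoxide beside an aldehyde.

4 to 3 to 1 (through 2): the O–Si bond, then the allylic C–O bond at the terminal (E)-methyl group, are removed. This leads back to a purchasable terpene alcohol that already holds the stereocentre and all ten carbons of the C2 substituents. The demand is E-selective oxidation of one of two geminal methyl groups and silylation of the primary hydroxyl only.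

## Other disconnections considered

Alternative 1: The cut is C3=C4 of ring B in a compound still lacking the side chain. Triene A2, an aryl ether of a tertiary carbinol with two enantiotopic vinyl groups, would be closed onto its styrene by Mo(N-2,6-iPr2C6H3)(CHCMe2Ph)(3,3'-di-tert-butyl-5,5',6,6'-tetramethylbiphenyl-2,2'-diolate) to give A1 with loss of ethylene. The catalyst alone would choose which vinyl group enters ring B and so fix C2.
- In favour: C2 would be made by catalysis from achiral material, independent of the supply and enantiomeric purity of a terpene alcohol. On the origin of configuration this plan is the better one. The bond formed is the same as in step 5.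
- Against: A2 needs an aryl–O bond to a doubly allylic tertiary carbon, harder to make and easier to ionise than the bond in 7. The alkylidene is very sensitive to air and moisture, and it must tell apart two vinyl groups on a carbon whose other substituents give little bias.
- Against: A1 carries only a vinyl group where the five-carbon chain belongs. A chemoselective hydroboration beside C3=C4 and a B-alkyl coupling with a three-carbon (E)-iodoalkene would have to follow.
- Comparison: the ethylene bridge must already be present in A2, so this cut does nothing for the linker. Mechanistically the enantio-determining step is less secure than the simple carry-over of configuration in the chosen plan, and the route would be longer by the chain-extension steps.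

Alternative 2: The cut is O1–C8a. In fluoroarene A4 the E-styrene holds the tertiary hydroxyl away from the ring. Energy transfer from fac-Ir(ppy)3 under blue light would give the Z-isomer, whose potassium alkoxide (KOtBu) displaces the fluoride para to the formyl group to give A3.
- In favour: A4 should be reachable by one Heck arylation of the vinyl group of 4. The aryl–O bond is made intramolecularly, which is easier for a tertiary alkoxide than the intermolecular substitution of step 3. No metathesis catalyst has to choose between alkenes. For the construction of ring B this plan is at least the equal of the chosen one and one step shorter up to the chromene.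
- Against: a photostationary E/Z mixture must be drained by cyclisation while an alkoxide base sits beside an aldehyde.
- Against, and more serious: A3 ends in a formyl group at C6. Turning it into the Cα–Cβ bridge means an olefination to a stilbene and then a reduction that must spare C3=C4 and the side-chain alkene, or a longer homologation.
- Comparison: the chosen plan avoids that reduction altogether. The total step count would be similar or higher, and the least selective step would fall at the end.

Alternative 3: The cuts are O1–C2 and C3–C4. Salicylaldehyde A6 and the β,β-disubstituted enal A7 would be combined by a diarylprolinol silyl ether and an acid cocatalyst. The phenol adds to the β-carbon of the iminium ion, the enamine closes onto the aryl aldehyde, and loss of water gives A5.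
- In favour: ring B and C2 arise in one metal-free catalytic step from two achiral fragments. On convergence and on bonds formed in the ring-forming step this plan is the better one, and it does not depend on 1.
- Against: oxa-Michael addition to a β,β-disubstituted iminium ion to make a fully substituted C2 is slow and reversible. E/Z isomerisation of the iminium ion and of A7 would blur the facial choice, so enantioselectivity could not be relied on.
- Against: A5 carries a formyl group at C3 that the target lacks, which costs a decarbonylation (for example RhCl(PPh3)3 with heating). A6 needs the ethylene bridge built beforehand.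
- Comparison: longer and stereochemically less secure than carrying the configuration over from 1.

Key step: step 7

Assumption: (S)-(+)-linalool of high enantiomeric purity is taken as purchasable. No bond to its carbinol carbon is made or broken in the route, and the ranking of the four substituents does not change, so the descriptor stays S from 1 to 18.

## Route

Step 1
Reactants: 1 (S)-linalool
Product: 3 (S,E)-2,6-dimethylocta-2,7-diene-1,6-diol, via (S,E)-6-hydroxy-2,6-dimethylocta-2,7-dienal 2 (not isolated)
Conditions: SeO2 (cat.), t-BuOOH, salicylic acid (cat.), CH2Cl2, rt; then NaBH4, MeOH, 0 °C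
Reagents that add atoms: tert-butyl hydroperoxide, CC(C)(C)OO (source of the new oxygen atom, passed on by SeO2, O=[Se]=O)
Why: Riley allylic oxidation (ene reaction of SeO2, then [2,3]-sigmatropic shift) attacks the trisubstituted alkene at the methyl group trans to the chain and should give the (E)-allylic alcohol; the share over-oxidised to enal 2 is returned to 3 by the borohydride, and the tertiary carbinol and its vinyl group have no allylic hydrogen to react.

Step 2
Reactants: 3 (S,E)-2,6-dimethylocta-2,7-diene-1,6-diol
Product: 4 (S,E)-8-(tert-butyldimethylsilyloxy)-3,7-dimethylocta-1,6-dien-3-ol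
Conditions: TBSCl, imidazole, CH2Cl2, 0 °C
Reagents that add atoms: tert-butyldimethylsilyl chloride, CC(C)(C)[Si](C)(C)Cl
Why: Silylation under imidazole catalysis is strongly selective for the primary over the tertiary hydroxyl, so the tertiary alcohol stays free for the next step.

Step 3
Reactants: 4 (S,E)-8-(tert-butyldimethylsilyloxy)-3,7-dimethylocta-1,6-dien-3-ol; 5 5-bromo-2-fluorobenzaldehyde
Product: 7 5-bromo-2-{[(S,E)-8-(tert-butyldimethylsilyloxy)-3,7-dimethylocta-1,6-dien-3-yl]oxy}benzaldehyde, via potassium alkoxide 6 (not isolated)
Conditions: KN(SiMe3)2 (slightly less than 4), THF, 0 °C; then 5, 0 °C → rt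
Reagents that add atoms: none
Why: Nucleophilic aromatic substitution by addition–elimination: the ortho formyl group stabilises the Meisenheimer adduct and fluoride is the best leaving group, while the bromide is not displaced; only the aryl C–O bond forms, so the stereocentre is carried over unchanged, and the base is kept below one equivalent so that no silylamide is left to attack the aldehyde.

Step 4
Reactants: 7 5-bromo-2-{[(S,E)-8-(tert-butyldimethylsilyloxy)-3,7-dimethylocta-1,6-dien-3-yl]oxy}benzaldehyde
Product: 8 4-bromo-1-{[(S,E)-8-(tert-butyldimethylsilyloxy)-3,7-dimethylocta-1,6-dien-3-yl]oxy}-2-vinylbenzene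
Conditions: Ph3PCH3Br, KOtBu, THF, 0 °C → rt
Reagents that add atoms: methyltriphenylphosphonium bromide, C[P+](c1ccccc1)(c1ccccc1)c1ccccc1.[Br-]
Why: Wittig methylenation of a non-enolisable aryl aldehyde; the silyl ether, the aryl bromide and the tertiary ether are inert to the ylide.

Step 5
Reactants: 8 4-bromo-1-{[(S,E)-8-(tert-butyldimethylsilyloxy)-3,7-dimethylocta-1,6-dien-3-yl]oxy}-2-vinylbenzene
Product: 9 (S)-6-bromo-2-[(E)-5-(tert-butyldimethylsilyloxy)-4-methylpent-3-enyl]-2-methyl-2H-chromene
Conditions: first-generation Grubbs catalyst RuCl2(=CHPh)(PCy3)2 (cat.), CH2Cl2, 40 °C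
Reagents that add atoms: none
Why: Ring-closing metathesis of a 2-(allyloxy)styrene, a known route to 2,2-disubstituted 2H-chromenes: the carbene loads on the unhindered styrene and closes the six-membered ring B onto the vinyl group with loss of ethylene; this bisphosphine catalyst is reluctant towards trisubstituted alkenes, which disfavours closure onto the side chain, and C2 is not touched.

Step 6
Reactants: 10 catechol
Product: 11 1,2-bis(methoxymethoxy)benzene
Conditions: MOMCl, i-Pr2NEt, CH2Cl2, 0 °C → rt
Reagents that add atoms: chloromethyl methyl ether, COCCl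
Why: Double O-alkylation of the phenol by the α-chloro ether through its oxocarbenium ion; the acetals protect the catechol and act as directing groups for the lithiation.

Step 7
Reactants: 11 1,2-bis(methoxymethoxy)benzene; 12 vinylboronic acid pinacol ester; 9 (S)-6-bromo-2-[(E)-5-(tert-butyldimethylsilyloxy)-4-methylpent-3-enyl]-2-methyl-2H-chromene
Product: 15 (2S)-6-[2-(2,3-bis(methoxymethoxy)phenyl)-2-(4,4,5,5-tetramethyl-1,3,2-dioxaborolan-2-yl)ethyl]-2-[(E)-5-(tert-butyldimethylsilyloxy)-4-methylpent-3-enyl]-2-methyl-2H-chromene (both configurations at the boron-bearing carbon), via 2,3-bis(methoxymethoxy)phenyllithium 13 (not isolated), via lithium aryl(vinyl)pinacolatoborate 14 (not isolated)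
Conditions: n-BuLi (slightly less than 11), THF, 0 °C; then 12, 0 °C → rt; then 9, Pd(OAc)2 (cat.), Mandyphos ligand 1,1'-bis[bis(4-methoxy-3,5-dimethylphenyl)phosphino]-2,2'-bis[α-(dimethylamino)benzyl]ferrocene (cat.), NaOTf, THF, 60 °C
Reagents that add atoms: none
Why: Directed ortho-lithiation of 11 (the acetal oxygens chelate lithium and the two positions next to them are equivalent) gives 13 free of lithium halide and of residual butyllithium, and 13 adds to the empty orbital on boron of 12 to give the four-coordinate vinylboronate 14. Oxidative addition of the C6–Br bond of 9 to zerovalent palladium and removal of bromide by NaOTf leave a cationic arylpalladium species that binds the vinyl group of 14. This binding triggers a 1,2-metalate shift: the ring-C aryl group moves from boron to the boron-bearing carbon anti to the metal while palladium bonds to the terminal carbon, and reductive elimination then forms C6–Cα and returns zerovalent palladium. The closest known reaction type is the palladium-catalysed conjunctive cross-coupling of vinylboron ate complexes with aryl triflates and halides. No ring is closed. The one new stereocentre, the boron-bearing Cβ, is biased only by the chiral ligand and needs no control because step 8 deletes it. The selectivity that matters is metalate shift over direct Suzuki transfer of aryl or vinyl from boron; the wide-bite-angle ferrocenyl bisphosphine, the weakly coordinating triflate and the halide-free ate complex favour alkene binding over transmetalation, and the aryl group migrates in preference to the pinacol oxygens. The silyl ether, the acetals, C3=C4 and the trisubstituted alkene take no part under these neutral conditions.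

Step 8
Reactants: 15 (2S)-6-[2-(2,3-bis(methoxymethoxy)phenyl)-2-(4,4,5,5-tetramethyl-1,3,2-dioxaborolan-2-yl)ethyl]-2-[(E)-5-(tert-butyldimethylsilyloxy)-4-methylpent-3-enyl]-2-methyl-2H-chromene
Product: 17 (E)-5-[(S)-6-{2-[2,3-bis(methoxymethoxy)phenyl]ethyl}-2-methyl-2H-chromen-2-yl]-2-methylpent-2-en-1-ol, via desilylated boronate 16 (not isolated)
Conditions: Bu4NF·3H2O (excess), THF/toluene, rt → 60 °C
Reagents that add atoms: none
Why: Fluoride first cleaves the primary silyl ether at room temperature to give 16; on warming it adds to boron, and the benzylic C–B bond of the resulting boronate complex is protonated by the water of hydration (known protodeboronation of benzylic pinacol boronates), which removes the stereocentre at Cβ and leaves C2, the acetals and both alkenes untouched.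

Step 9
Reactants: 17 (E)-5-[(S)-6-{2-[2,3-bis(methoxymethoxy)phenyl]ethyl}-2-methyl-2H-chromen-2-yl]-2-methylpent-2-en-1-ol
Product: 18 3-{2-[(S)-2-[(E)-5-hydroxy-4-methylpent-3-enyl]-2-methyl-2H-chromen-6-yl]ethyl}benzene-1,2-diol
Conditions: HCl (dilute), MeOH/THF (degassed), rt → 40 °C, argon
Reagents that add atoms: none
Why: Acid-catalysed acetal exchange with methanol releases both phenols as dimethoxymethane; aryl methoxymethyl ethers cleave under dilute acid that 2,2-dialkyl-2H-chromenes and a primary allylic alcohol of this type should tolerate, and exclusion of air protects the catechol.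

## Compound list

1 | (S)-linalool | CC(C)=CCC[C@@](O)(C)C=C | starting material
2 | (S,E)-6-hydroxy-2,6-dimethylocta-2,7-dienal | C/C(=C\CC[C@@](O)(C)C=C)C=O | intermediate (not isolated)
3 | (S,E)-2,6-dimethylocta-2,7-diene-1,6-diol | C/C(=C\CC[C@@](O)(C)C=C)CO | intermediate
4 | (S,E)-8-(tert-butyldimethylsilyloxy)-3,7-dimethylocta-1,6-dien-3-ol | C/C(=C\CC[C@@](O)(C)C=C)CO[Si](C)(C)C(C)(C)C | intermediate
5 | 5-bromo-2-fluorobenzaldehyde | O=Cc1cc(Br)ccc1F | starting material
6 | potassium (S,E)-8-(tert-butyldimethylsilyloxy)-3,7-dimethylocta-1,6-dien-3-olate | C/C(=C\CC[C@@]([O-])(C)C=C)CO[Si](C)(C)C(C)(C)C.[K+] | intermediate (not isolated)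
7 | 5-bromo-2-{[(S,E)-8-(tert-butyldimethylsilyloxy)-3,7-dimethylocta-1,6-dien-3-yl]oxy}benzaldehyde | C/C(=C\CC[C@@](Oc1ccc(Br)cc1C=O)(C)C=C)CO[Si](C)(C)C(C)(C)C | intermediate
8 | 4-bromo-1-{[(S,E)-8-(tert-butyldimethylsilyloxy)-3,7-dimethylocta-1,6-dien-3-yl]oxy}-2-vinylbenzene | C/C(=C\CC[C@@](Oc1ccc(Br)cc1C=C)(C)C=C)CO[Si](C)(C)C(C)(C)C | intermediate
9 | (S)-6-bromo-2-[(E)-5-(tert-butyldimethylsilyloxy)-4-methylpent-3-enyl]-2-methyl-2H-chromene | C/C(=C\CC[C@@]1(C)C=Cc2cc(Br)ccc2O1)CO[Si](C)(C)C(C)(C)C | intermediate
10 | catechol | Oc1ccccc1O | starting material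
11 | 1,2-bis(methoxymethoxy)benzene | COCOc1ccccc1OCOC | intermediate
12 | vinylboronic acid pinacol ester | C=CB1OC(C)(C)C(C)(C)O1 | starting material
13 | 2,3-bis(methoxymethoxy)phenyllithium | [Li]c1cccc(OCOC)c1OCOC | intermediate (not isolated)
14 | lithium [2,3-bis(methoxymethoxy)phenyl](vinyl)(pinacolato)borate | [Li+].C=C[B-]1(c2cccc(OCOC)c2OCOC)OC(C)(C)C(C)(C)O1 | intermediate (not isolated)
15 | (2S)-6-[2-(2,3-bis(methoxymethoxy)phenyl)-2-(4,4,5,5-tetramethyl-1,3,2-dioxaborolan-2-yl)ethyl]-2-[(E)-5-(tert-butyldimethylsilyloxy)-4-methylpent-3-enyl]-2-methyl-2H-chromene, both configurations at the boron-bearing carbon | C/C(=C\CC[C@@]1(C)C=Cc2cc(CC(B3OC(C)(C)C(C)(C)O3)c3cccc(OCOC)c3OCOC)ccc2O1)CO[Si](C)(C)C(C)(C)C | intermediate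
16 | (E)-5-[(2S)-6-[2-(2,3-bis(methoxymethoxy)phenyl)-2-(4,4,5,5-tetramethyl-1,3,2-dioxaborolan-2-yl)ethyl]-2-methyl-2H-chromen-2-yl]-2-methylpent-2-en-1-ol | C/C(=C\CC[C@@]1(C)C=Cc2cc(CC(B3OC(C)(C)C(C)(C)O3)c3cccc(OCOC)c3OCOC)ccc2O1)CO | intermediate (not isolated)
17 | (E)-5-[(S)-6-{2-[2,3-bis(methoxymethoxy)phenyl]ethyl}-2-methyl-2H-chromen-2-yl]-2-methylpent-2-en-1-ol | C/C(=C\CC[C@@]1(C)C=Cc2cc(CCc3cccc(OCOC)c3OCOC)ccc2O1)CO | intermediate
18 | 3-{2-[(S)-2-[(E)-5-hydroxy-4-methylpent-3-enyl]-2-methyl-2H-chromen-6-yl]ethyl}benzene-1,2-diol | C/C(=C\CC[C@@]1(C)C=Cc2cc(CCc3cccc(O)c3O)ccc2O1)CO | target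

## Step count and least certain steps

Total: 9 steps. Longest linear sequence: 8 steps (steps 1–5, then 7–9, from 1); the second branch (step 6) joins at step 7.

Step 7 (key step). Direct transmetalation may outrun the metalate shift, giving transfer of the aryl or vinyl group from boron to palladium. The migration of an ortho-substituted, electron-rich aryl group may also be slow, and the bromide released may suppress the cationic pathway. Fallback, from 11 and 9, rejoining at 17: 11 is lithiated as before (13) and quenched with DMF to give 2,3-bis(methoxymethoxy)benzaldehyde F1. Wittig methylenation gives 1,2-bis(methoxymethoxy)-3-vinylbenzene F2. Anti-Markovnikov hydroboration with 9-borabicyclo[3.3.1]nonane gives the B-alkyl borane F3. A B-alkyl Suzuki coupling of F3 with 9 (PdCl2(dppf), K3PO4, THF/water) gives the bridged silyl ether F4. Bu4NF at room temperature then removes the silyl group to give 17. The bridge is then built one bond at a time, again without a hydrogenation, at the cost of three extra steps.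

Step 3. The hindered tertiary alkoxide may add to the formyl group and pass on hydride (Cannizzaro–Tishchenko type consumption of the aldehyde), or substitution may be too slow for steric reasons. Fallback, from 4 (as its alkoxide 6), rejoining at 7: substitution on 5-bromo-2-fluorobenzonitrile, which has no electrophilic carbonyl, gives the aryl ether nitrile F5. Reduction with i-Bu2AlH in toluene at −78 °C and aqueous acid work-up, through the aldimine F6, then gives 7.

Step 5. Ring closure onto the side-chain alkene (a five-membered carbocycle from the 1,6-diene) or sluggish engagement of the hindered vinyl group may compete with closure of ring B. Fallback, from 8, rejoining at 9: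
- Bu4NF frees the allylic alcohol F7.
- MnO2 oxidises it to the enal F8, whose conjugated trisubstituted double bond is inert to ruthenium carbenes.
- Ring-closing metathesis with the second-generation catalyst RuCl2(=CHPh)(H2IMes)(PCy3) gives the chromene enal F9.
- NaBH4 with CeCl3 gives the chromene allylic alcohol F10.
- TBSCl and imidazole return 9.

Step 8. The C–B bond may resist fluoride-induced cleavage, because the electron-rich ring C stabilises the developing benzylic carbanion poorly, while the silyl ether is lost regardless. Fallback, from 15, rejoining at 17: PhLi adds to boron to give the phenyl ate complex F11. Single-electron oxidation under blue light with Ir[dF(CF3)ppy]2(dtbbpy)PF6 and PhSH releases the benzylic radical, which takes a hydrogen atom from the thiol. This radical protodeboronation of pinacol boronates via aryl ate complexes gives the silyl ether F4, and Bu4NF at room temperature then gives 17.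

Step 9. Acid may ionise the allylic alcohol or the C2–O1 bond before both acetals are gone, and the freed catechol may oxidise. Fallback, from 10 and 9, rejoining at 18, with no acid at any point:
- 10 is protected with 2-(trimethylsilyl)ethoxymethyl chloride and i-Pr2NEt as the bis-ether F12.
- Directed lithiation gives F13, and addition to 12 gives the ate complex F14.
- The same conjunctive coupling with 9 gives boronate F15.
- Bu4NF in DMPU with warming then removes boron, the silyl ether and both fluoride-labile acetals (with loss of ethylene and formaldehyde) to give 18 directly.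

## Further compounds

F1 | step 7 | 2,3-bis(methoxymethoxy)benzaldehyde | O=Cc1cccc(OCOC)c1OCOC
F2 | step 7 | 1,2-bis(methoxymethoxy)-3-vinylbenzene | C=Cc1cccc(OCOC)c1OCOC
F3 | step 7 | 9-{2-[2,3-bis(methoxymethoxy)phenyl]ethyl}-9-borabicyclo[3.3.1]nonane | COCOc1cccc(CCB2C3CCCC2CCC3)c1OCOC
F4 | step 7 | (S)-6-{2-[2,3-bis(methoxymethoxy)phenyl]ethyl}-2-[(E)-5-(tert-butyldimethylsilyloxy)-4-methylpent-3-enyl]-2-methyl-2H-chromene | C/C(=C\CC[C@@]1(C)C=Cc2cc(CCc3cccc(OCOC)c3OCOC)ccc2O1)CO[Si](C)(C)C(C)(C)C
F5 | step 3 | 5-bromo-2-{[(S,E)-8-(tert-butyldimethylsilyloxy)-3,7-dimethylocta-1,6-dien-3-yl]oxy}benzonitrile | C/C(=C\CC[C@@](Oc1ccc(Br)cc1C#N)(C)C=C)CO[Si](C)(C)C(C)(C)C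
F6 | step 3 | 1-(5-bromo-2-{[(S,E)-8-(tert-butyldimethylsilyloxy)-3,7-dimethylocta-1,6-dien-3-yl]oxy}phenyl)methanimine | C/C(=C\CC[C@@](Oc1ccc(Br)cc1C=N)(C)C=C)CO[Si](C)(C)C(C)(C)C
F7 | step 5 | (S,E)-6-(4-bromo-2-vinylphenoxy)-2,6-dimethylocta-2,7-dien-1-ol | C/C(=C\CC[C@@](Oc1ccc(Br)cc1C=C)(C)C=C)CO
F8 | step 5 | (S,E)-6-(4-bromo-2-vinylphenoxy)-2,6-dimethylocta-2,7-dienal | C/C(=C\CC[C@@](Oc1ccc(Br)cc1C=C)(C)C=C)C=O
F9 | step 5 | (E)-5-[(S)-6-bromo-2-methyl-2H-chromen-2-yl]-2-methylpent-2-enal | C/C(=C\CC[C@@]1(C)C=Cc2cc(Br)ccc2O1)C=O
F10 | step 5 | (E)-5-[(S)-6-bromo-2-methyl-2H-chromen-2-yl]-2-methylpent-2-en-1-ol | C/C(=C\CC[C@@]1(C)C=Cc2cc(Br)ccc2O1)CO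
F11 | step 8 | lithium phenyl ate complex of boronate 15 | [Li+].C/C(=C\CC[C@@]1(C)C=Cc2cc(CC([B-]3(c4ccccc4)OC(C)(C)C(C)(C)O3)c3cccc(OCOC)c3OCOC)ccc2O1)CO[Si](C)(C)C(C)(C)C
F12 | step 9 | 1,2-bis{[2-(trimethylsilyl)ethoxy]methoxy}benzene | C[Si](C)(C)CCOCOc1ccccc1OCOCC[Si](C)(C)C
F13 | step 9 | 2,3-bis{[2-(trimethylsilyl)ethoxy]methoxy}phenyllithium | [Li]c1cccc(OCOCC[Si](C)(C)C)c1OCOCC[Si](C)(C)C
F14 | step 9 | lithium (2,3-bis{[2-(trimethylsilyl)ethoxy]methoxy}phenyl)(vinyl)(pinacolato)borate | [Li+].C=C[B-]1(c2cccc(OCOCC[Si](C)(C)C)c2OCOCC[Si](C)(C)C)OC(C)(C)C(C)(C)O1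
F15 | step 9 | (2S)-6-[2-(2,3-bis{[2-(trimethylsilyl)ethoxy]methoxy}phenyl)-2-(4,4,5,5-tetramethyl-1,3,2-dioxaborolan-2-yl)ethyl]-2-[(E)-5-(tert-butyldimethylsilyloxy)-4-methylpent-3-enyl]-2-methyl-2H-chromene | C/C(=C\CC[C@@]1(C)C=Cc2cc(CC(B3OC(C)(C)C(C)(C)O3)c3cccc(OCOCC[Si](C)(C)C)c3OCOCC[Si](C)(C)C)ccc2O1)CO[Si](C)(C)C(C)(C)C
A1 | alternative 1 | (S)-6-[2-(2,3-bis(methoxymethoxy)phenyl)ethyl]-2-methyl-2-vinyl-2H-chromene | C=C[C@@]1(C)C=Cc2cc(CCc3cccc(OCOC)c3OCOC)ccc2O1
A2 | alternative 1 | 1,2-bis(methoxymethoxy)-3-{2-[4-(3-methylpenta-1,4-dien-3-yloxy)-3-vinylphenyl]ethyl}benzene | C=CC(C)(C=C)Oc1ccc(CCc2cccc(OCOC)c2OCOC)cc1C=C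
A3 | alternative 2 | (S)-2-[(E)-5-(tert-butyldimethylsilyloxy)-4-methylpent-3-enyl]-2-methyl-2H-chromene-6-carbaldehyde | C/C(=C\CC[C@@]1(C)C=Cc2cc(C=O)ccc2O1)CO[Si](C)(C)C(C)(C)C
A4 | alternative 2 | 4-fluoro-3-[(S,1E,6E)-8-(tert-butyldimethylsilyloxy)-3-hydroxy-3,7-dimethylocta-1,6-dienyl]benzaldehyde | C/C(=C\CC[C@@](O)(C)/C=C/c1cc(C=O)ccc1F)CO[Si](C)(C)C(C)(C)C
A5 | alternative 3 | (S)-6-[2-(2,3-bis(methoxymethoxy)phenyl)ethyl]-2-[(E)-5-(tert-butyldimethylsilyloxy)-4-methylpent-3-enyl]-2-methyl-2H-chromene-3-carbaldehyde | C/C(=C\CC[C@@]1(C)C(C=O)=Cc2cc(CCc3cccc(OCOC)c3OCOC)ccc2O1)CO[Si](C)(C)C(C)(C)C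
A6 | alternative 3 | 5-{2-[2,3-bis(methoxymethoxy)phenyl]ethyl}-2-hydroxybenzaldehyde | O=Cc1cc(CCc2cccc(OCOC)c2OCOC)ccc1O
A7 | alternative 3 | (2E,6E)-8-(tert-butyldimethylsilyloxy)-3,7-dimethylocta-2,6-dienal | C/C(=C\CC/C(C)=C/C=O)CO[Si](C)(C)C(C)(C)C
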